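The route rests on disconnecting the dimethoxylated benzene ring of the 6,7-dimethoxycoumarin half. In that ring C8a bears the lactone oxygen, C6 (para to it) and C7 each bear a methoxy group, and C4a bears the carbon chain. This is a 2-alkyl-4,5-dimethoxyphenol, the pattern a Dötz benzannulation delivers directly. In one operation a methoxy(1-methoxyvinyl)carbene complex of zerovalent chromium, one CO ligand and a terminal alkyne form C5–C6, C4a–C8a and C8–C8a and create the C8a hydroxyl. The alkyne partner is the umbelliferone ether of methyl 2-hydroxypent-4-ynoate, so the phenol emerges beside a CH2CH(OAr)CO2Me arm. Lactonization and C3–C4 dehydrogenation then finish the second coumarin.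

Key step: step 5

Assumption: 11, 13 and 14 are racemates whose single sp3 centre is erased in step 7, and the η6 complex 12 is written in SMILES as the arene dot-joined to a Cr(CO)3 fragment.

Step 1
Reactants: 1 methyl vinyl ether; 2 chromium hexacarbonyl
Product: 5 pentacarbonyl[methoxy(1-methoxyvinyl)carbene]chromium, via 1-methoxyvinyllithium 3 (not isolated), via lithium acylchromate 4 (not isolated)
Conditions: t-BuLi, THF, −78 to 0 °C; Cr(CO)6, Et2O, −78 °C to rt; Me3OBF4, CH2Cl2, 0 °C; used freshly
Reagents that add atoms: trimethyloxonium tetrafluoroborate (Me3OBF4), C[O+](C)C.F[B-](F)(F)F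
Why: Fischer carbene synthesis, in which the α-lithiated enol ether adds to a CO ligand of Cr(CO)6 and the resulting acyl chromate is methylated on oxygen by the hard oxonium salt, a sequence established for α-lithiated enol ethers.

Step 2
Reactants: 6 umbelliferone; 7 dimethyl bromomalonate
Product: 8 dimethyl 2-[(2-oxo-2H-chromen-7-yl)oxy]malonate
Conditions: K2CO3, acetone, reflux
Reagents that add atoms: none
Why: Williamson-type SN2 O-alkylation of the acidic 7-hydroxycoumarin at the doubly activated bromomalonate carbon, under anhydrous carbonate conditions that leave the lactone and both esters intact.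

Step 3
Reactants: 8 dimethyl 2-[(2-oxo-2H-chromen-7-yl)oxy]malonate; 9 propargyl bromide
Product: 10 dimethyl 2-[(2-oxo-2H-chromen-7-yl)oxy]-2-(prop-2-yn-1-yl)malonate
Conditions: Cs2CO3, DMF, rt
Reagents that add atoms: none
Why: Malonic ester C-alkylation, in which the aryloxymalonate anion displaces bromide from the unhindered propargylic carbon and, having only one acidic hydrogen, cannot be alkylated twice.

Step 4
Reactants: 10 dimethyl 2-[(2-oxo-2H-chromen-7-yl)oxy]-2-(prop-2-yn-1-yl)malonate
Product: 11 methyl 2-[(2-oxo-2H-chromen-7-yl)oxy]pent-4-ynoate (racemic)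
Conditions: LiCl, H2O (2 equiv), DMSO, 140 °C; dilute HCl work-up
Reagents that add atoms: none
Why: Krapcho dealkoxycarbonylation, in which chloride demethylates one ester, the carboxylate loses CO2 and water protonates the aryloxy-stabilized enolate, so the C2 centre forms as a racemate, which is acceptable because that centre is erased in step 7.

Step 5
Reactants: 11 methyl 2-[(2-oxo-2H-chromen-7-yl)oxy]pent-4-ynoate (racemic); 5 pentacarbonyl[methoxy(1-methoxyvinyl)carbene]chromium
Product: 13 methyl 3-(2-hydroxy-4,5-dimethoxyphenyl)-2-[(2-oxo-2H-chromen-7-yl)oxy]propanoate (racemic), via Cr(CO)3 arene complex 12 (not isolated)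
Conditions: 5 (1.3 equiv), degassed THF, 50 °C; then air, daylight, EtOAc, rt
Reagents that add atoms: none
Why: Dötz benzannulation: loss of one CO from 5 opens a site for the alkyne, which inserts into the Cr=C bond (C5–C6) to give a vinylcarbene; CO insertion (C4a–C8a) then gives a chromium-bound dienylketene, whose 6π-electrocyclization (C8–C8a) and enolization deliver the phenol as its Cr(CO)3 complex 12, freed by air and light. The closest known reaction type is the benzannulation of α-substituted alkenyl(methoxy)carbene complexes of zerovalent chromium, α-alkoxyalkenyl ones included, with terminal alkynes. The benzene ring is closed by thermal six-electron electrocyclic ring closure of the dienylketene, overall a [3+2+1] assembly from three carbons of the carbene ligand, two alkyne carbons and one CO. No stereocentre is formed and the racemic side-chain centre is a spectator. The step needs regioselective insertion, secured because the terminal alkyne bonds through its unsubstituted carbon to the carbene carbon so that the tethered carbon ends next to the new hydroxyl, and phenol formation over cyclopentannulation, favoured by chromium, an alkenyl carbene with a free CH2 terminus and a donor solvent. Neutral conditions spare the coumarin lactone, ester and aryl ether, and oxidant-free demetalation avoids quinone formation.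

Step 6
Reactants: 13 methyl 3-(2-hydroxy-4,5-dimethoxyphenyl)-2-[(2-oxo-2H-chromen-7-yl)oxy]propanoate (racemic)
Product: 14 6,7-dimethoxy-3-[(2-oxo-2H-chromen-7-yl)oxy]chroman-2-one (racemic)
Conditions: p-TsOH·H2O (cat.), toluene, 90 °C
Reagents that add atoms: none
Why: Acid-catalysed lactonization (intramolecular transesterification) of the ortho-hydroxyaryl propanoate closes the six-membered chroman-2-one with loss of methanol and masks the oxidation-prone phenol before a quinone oxidant is used.

Step 7
Reactants: 14 6,7-dimethoxy-3-[(2-oxo-2H-chromen-7-yl)oxy]chroman-2-one (racemic)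
Product: 15 daphnoretin methyl ether, 6,7-dimethoxy-3-[(2-oxo-2H-chromen-7-yl)oxy]-2H-chromen-2-one
Conditions: DDQ, 1,4-dioxane, reflux
Reagents that add atoms: none
Why: DDQ dehydrogenation, in which hydride abstraction from benzylic C4 (assisted by the C7 methoxy para to C4a and by the ring oxygen on C8a) and loss of the acidic C3 proton give the conjugated coumarin and remove the only stereocentre, while the existing coumarin and the aryl ether are inert to the quinone.

Compound list
1 | methyl vinyl ether | COC=C | starting material
2 | chromium hexacarbonyl, Cr(CO)6 | O=C=[Cr](=C=O)(=C=O)(=C=O)(=C=O)=C=O | starting material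
3 | 1-methoxyvinyllithium | [Li]C(=C)OC | intermediate (not isolated)
4 | lithium pentacarbonyl(2-methoxyacryloyl)chromate | [Li+].[O-]C(C(=C)OC)=[Cr](=C=O)(=C=O)(=C=O)(=C=O)=C=O | intermediate (not isolated)
5 | pentacarbonyl[methoxy(1-methoxyvinyl)carbene]chromium | COC(=C)C(OC)=[Cr](=C=O)(=C=O)(=C=O)(=C=O)=C=O | intermediate
6 | umbelliferone (7-hydroxycoumarin) | Oc1ccc2ccc(=O)oc2c1 | starting material
7 | dimethyl bromomalonate | COC(=O)C(Br)C(=O)OC | starting material
8 | dimethyl 2-[(2-oxo-2H-chromen-7-yl)oxy]malonate | COC(=O)C(Oc1ccc2ccc(=O)oc2c1)C(=O)OC | intermediate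
9 | propargyl bromide | BrCC#C | starting material
10 | dimethyl 2-[(2-oxo-2H-chromen-7-yl)oxy]-2-(prop-2-yn-1-yl)malonate | COC(=O)C(CC#C)(Oc1ccc2ccc(=O)oc2c1)C(=O)OC | intermediate
11 | methyl 2-[(2-oxo-2H-chromen-7-yl)oxy]pent-4-ynoate (racemic) | COC(=O)C(CC#C)Oc1ccc2ccc(=O)oc2c1 | intermediate
12 | tricarbonyl{η6-[methyl 3-(2-hydroxy-4,5-dimethoxyphenyl)-2-[(2-oxo-2H-chromen-7-yl)oxy]propanoate]}chromium (Cr(CO)3 on the new benzene ring; diastereomer mixture) | COC(=O)C(Cc1cc(OC)c(OC)cc1O)Oc1ccc2ccc(=O)oc2c1.O=C=[Cr](=C=O)=C=O | intermediate (not isolated)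
13 | methyl 3-(2-hydroxy-4,5-dimethoxyphenyl)-2-[(2-oxo-2H-chromen-7-yl)oxy]propanoate (racemic) | COC(=O)C(Cc1cc(OC)c(OC)cc1O)Oc1ccc2ccc(=O)oc2c1 | intermediate
14 | 6,7-dimethoxy-3-[(2-oxo-2H-chromen-7-yl)oxy]chroman-2-one (racemic) | COc1cc2CC(Oc3ccc4ccc(=O)oc4c3)C(=O)Oc2cc1OC | intermediate
15 | daphnoretin methyl ether, 6,7-dimethoxy-3-[(2-oxo-2H-chromen-7-yl)oxy]-2H-chromen-2-one (achiral) | COc1cc2cc(Oc3ccc4ccc(=O)oc4c3)c(=O)oc2cc1OC | target

Total step count: 7. Longest linear sequence: 6 (steps 2 to 7 from umbelliferone 6); step 1 supplies carbene complex 5 as a one-step side branch.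

Steps most likely to fail

Step 5 (key benzannulation). What may go wrong: after alkyne insertion the sequence may close a five-membered ring without taking up CO, or the alkyne may oligomerize. The α-alkoxyvinyl complex may also decompose thermally before it engages the alkyne, and the electron-rich phenol may over-oxidize during demetalation. The fallback sets out from umbelliferone 6 and abandons the benzannulation for a condensation route. O-alkylation of 6 with tert-butyl bromoacetate (K2CO3, acetone, reflux) should give tert-butyl 2-[(2-oxo-2H-chromen-7-yl)oxy]acetate F1. Cleavage of the ester with CF3CO2H in CH2Cl2 should give 2-[(2-oxo-2H-chromen-7-yl)oxy]acetic acid F2. A Perkin-type condensation of F2 with commercial 2-hydroxy-4,5-dimethoxybenzaldehyde (Ac2O, Et3N, 120 °C) follows: O-acylation of the salicylaldehyde, then intramolecular aldol condensation and dehydration. This should close the 3-aryloxycoumarin ring and come back to the route at target 15.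

Step 7 (dehydrogenation). What may go wrong: hydride abstraction from C4 may be slow next to the electron-poor lactone, and the quinone may instead degrade the electron-rich dimethoxyarene or form adducts. The fallback sets out from 14 and replaces hydride abstraction by α-selenation and selenoxide elimination. Enolization of 14 with LiN(SiMe3)2 in THF at −78 °C and trapping with PhSeBr should give 6,7-dimethoxy-3-[(2-oxo-2H-chromen-7-yl)oxy]-3-(phenylselanyl)chroman-2-one F3. Oxidation with H2O2 (CH2Cl2, pyridine, 0 °C to rt) should give the selenoxide 6,7-dimethoxy-3-[(2-oxo-2H-chromen-7-yl)oxy]-3-(phenylseleninyl)chroman-2-one F4, which is not isolated. Its syn-elimination can only engage the C4 hydrogens, and it should come back to the route at 15.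

Step 4 (Krapcho dealkoxycarbonylation). What may go wrong: the base generated in the hot, wet medium may open the coumarin lactone or hydrolyse the surviving ester, and prolonged heating may erode the terminal alkyne. The fallback sets out from propargyl bromide 9 and umbelliferone 6 and bypasses the malonate sequence. A zinc-mediated Barbier propargylation of commercial methyl glyoxylate (COC(=O)C=O) with 9 (Zn, THF, 0 °C, aqueous NH4Cl work-up) should give methyl 2-hydroxypent-4-ynoate (racemic) F5. Mitsunobu etherification of 6 with F5 (PPh3, DIAD, THF, 0 °C to rt), an SN2 displacement at the ester α-carbon, should come back to the route at 11.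

Further compounds
F1 | step 5 | tert-butyl 2-[(2-oxo-2H-chromen-7-yl)oxy]acetate | CC(C)(C)OC(=O)COc1ccc2ccc(=O)oc2c1
F2 | step 5 | 2-[(2-oxo-2H-chromen-7-yl)oxy]acetic acid | OC(=O)COc1ccc2ccc(=O)oc2c1
F3 | step 7 | 6,7-dimethoxy-3-[(2-oxo-2H-chromen-7-yl)oxy]-3-(phenylselanyl)chroman-2-one (racemic) | COc1cc2CC(Oc3ccc4ccc(=O)oc4c3)([Se]c3ccccc3)C(=O)Oc2cc1OC
F4 | step 7 | 6,7-dimethoxy-3-[(2-oxo-2H-chromen-7-yl)oxy]-3-(phenylseleninyl)chroman-2-one (selenoxide, not isolated) | COc1cc2CC(Oc3ccc4ccc(=O)oc4c3)([Se](=O)c3ccccc3)C(=O)Oc2cc1OC
F5 | step 4 | methyl 2-hydroxypent-4-ynoate (racemic) | COC(=O)C(O)CC#C
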